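**Retrosynthetic overview**
1. Hypholomine B ⇐ desilylation of its tetra-TBS ether, formed in one thermal operation from a spirocyclopropyl pyran-2,4-dione carrying a β-keto-dioxinone: dioxinone → acylketene → pendant 4-hydroxy-2-pyranone, then donor–acceptor cyclopropane → trans-dihydrofuran (Cloke–Wilson).
2. β-Keto-dioxinone ⇐ vinylogous aldol of the dioxinone dienolate with a spirocyclopropane carbaldehyde, then oxidation.
3. Spirocyclopropane carbaldehyde ⇐ aminocatalytic Michael-initiated ring closure of 3-bromo-di-TBS-hispidin with di-TBS-caffeic aldehyde; this fixes C3 of the target, and C2 follows trans in the ring expansion.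
4. Both partners ⇐ 3,4-bis(TBSO)benzaldehyde: Wittig to the enal; triacetic acid lactone dianion aldol/dehydration, then NBS.
5. Ring order: fused pyranone (from triacetic acid lactone) → temporary cyclopropane → pendant pyranone and dihydrofuran together.

Assumption: the target is the (2S,3S)-trans isomer as written in the SMILES; the facial selectivity of the (S)-diarylprolinol catalyst is taken from its enal/bromomalonate cyclopropanations (if the sense is opposite, the (R)-catalyst is used).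
Abbreviations: TBS = tert-butyldimethylsilyl; Ar = 3,4-bis(tert-butyldimethylsilyloxy)phenyl; Sp = (1R,2S)-2-Ar-6-[(E)-2-Ar-ethenyl]-4,8-dioxo-5-oxaspiro[2.5]oct-6-en-1-yl (the spirocyclopropyl residue of 10 without its CHO group; spiro carbon as epimer mixture).

**Step 1**
Reactants: 1 3,4-dihydroxybenzaldehyde
Product: 2 3,4-bis(tert-butyldimethylsilyloxy)benzaldehyde
Conditions: TBSCl (2.5 equiv), imidazole (5 equiv), DMF, rt
Reagents that add atoms: tert-butyldimethylsilyl chloride (TBSCl), CC(C)(C)[Si](C)(C)Cl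
Why: Imidazole-mediated silylation of both phenols masks the catechol for the later base- and oxidant-mediated steps; no stereocentre is involved.

**Step 2**
Reactants: 2 3,4-bis(tert-butyldimethylsilyloxy)benzaldehyde; 3 (triphenylphosphoranylidene)acetaldehyde
Product: 4 (E)-3-Ar-prop-2-enal
Conditions: PhMe, 80 °C
Reagents that add atoms: none
Why: Wittig olefination with the stabilised formylmethylene ylide gives the (E)-enal selectively.

**Step 3**
Reactants: 5 4-hydroxy-6-methyl-2H-pyran-2-one (triacetic acid lactone); 2 3,4-bis(tert-butyldimethylsilyloxy)benzaldehyde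
Product: 8 6-[(E)-2-Ar-ethenyl]-4-hydroxy-2H-pyran-2-one (di-TBS hispidin), via dilithio dianion 6 (not isolated), via aldol adduct 7 (not isolated)
Conditions: LDA (commercial, 2.3 equiv), THF, −78 °C; add 2; AcOH; crude with TsOH·H2O (10 mol%), PhMe, 80 °C
Reagents that add atoms: none
Why: The C7 carbanion of the lactone dianion (vinylogous enolate) undergoes aldol addition to the aldehyde, and the p-silyloxybenzylic alcohol then dehydrates under acid (E1) to the conjugated (E)-styrylpyranone.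

**Step 4**
Reactants: 8 6-[(E)-2-Ar-ethenyl]-4-hydroxy-2H-pyran-2-one
Product: 9 3-bromo-6-[(E)-2-Ar-ethenyl]-4-hydroxy-2H-pyran-2-one
Conditions: NBS (1.0 equiv), CH2Cl2, 0 °C, dark
Reagents that add atoms: N-bromosuccinimide (NBS), O=C1CCC(=O)N1Br
Why: Electrophilic bromination occurs at C3 of the 4-hydroxy-2-pyranone enol, the most nucleophilic carbon (as for triacetic acid lactone itself), ahead of the styrene and the silylated arene.

**Step 5**
Reactants: 9 3-bromo-6-[(E)-2-Ar-ethenyl]-4-hydroxy-2H-pyran-2-one; 4 (E)-3-Ar-prop-2-enal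
Product: 10 (1R,2S)-2-Ar-6-[(E)-2-Ar-ethenyl]-4,8-dioxo-5-oxaspiro[2.5]oct-6-ene-1-carbaldehyde (formyl trans to Ar; spiro carbon as epimer mixture)
Conditions: (S)-α,α-diphenylprolinol TMS ether (20 mol%), 2,6-lutidine (1.1 equiv), CH2Cl2, 0 °C
Reagents that add atoms: none
Why: Proposed new method: Michael-initiated ring closure under iminium–enamine catalysis, the closest known type being the diarylprolinol-silyl-ether cyclopropanation of enals with bromomalonates and with cyclic α-halo C–H acids (3-chlorooxindoles, halobarbiturates) — the 4-oxidopyranone of 9 adds through C3 to the unshielded face of the iminium β-carbon of 4, and the resulting enamine displaces bromide at the now tertiary, doubly carbonyl-activated carbon (3-exo-tet), which sets the aryl-bearing carbon (S) by catalyst control and the formyl-bearing carbon (R) trans to it by the anti ring closure.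

**Step 6**
Reactants: 10 spirocyclopropane carbaldehyde (Sp-CHO); 11 2,2,6-trimethyl-4H-1,3-dioxin-4-one
Product: 13 6-[2-hydroxy-2-(Sp)ethyl]-2,2-dimethyl-4H-1,3-dioxin-4-one (carbinol epimers), via lithium dienolate 12 (not isolated)
Conditions: 11, LDA (commercial, 1.1 equiv), THF, −78 °C; add 10, −78 °C, 20 min; AcOH at −78 °C
Reagents that add atoms: none
Why: Vinylogous aldol addition of the dioxinone lithium dienolate (γ-selective) goes to the aldehyde, which at −78 °C is far more electrophilic than the vinylogous-ester ketone or the enol lactone; the new carbinol centre forms as a mixture and is removed in step 7.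

**Step 7**
Reactants: 13 6-[2-hydroxy-2-(Sp)ethyl]-2,2-dimethyl-4H-1,3-dioxin-4-one
Product: 17 (2S,3S)-2-Ar-6-[(E)-2-Ar-ethenyl]-3-(4-hydroxy-2-oxo-2H-pyran-6-yl)-2,3-dihydro-4H-furo[3,2-c]pyran-4-one (2,3-trans), via β-keto-dioxinone 14 (not isolated), via acylketene 15 (not isolated), via pyranonyl spirocyclopropane 16 (not isolated)
Conditions: DMP (1.3 equiv), NaHCO3, CH2Cl2, 0 °C → rt; aqueous work-up; crude in PhMe (0.01 M), 110 °C, 2 h
Reagents that add atoms: none
Why: Proposed new method: tandem acylketene pyranone annulation/Cloke–Wilson ring expansion, each half being a known reaction type (thermolysis of 6-(2-oxoalkyl)dioxinones to 6-substituted 4-hydroxy-2-pyranones; acid-promoted ring-opening cyclisation of 2-aryl 1,3-dione spirocyclopropanes to 2-aryl-2,3-dihydrofurans) — after Dess–Martin oxidation, retro-[4+2] loss of acetone gives acylketene 15, whose enol oxygen closes the pendant pyranone 16, and this new vinylogous acid (pKa about 5) activates the spiro-dione so that the bond from the spiro carbon to the electron-rich benzylic carbon ionises and the ketone oxygen closes the dihydrofuran anti to the pyranone at C3, which keeps C3 as set in step 5 and sets C2 trans (2S,3S).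

**Step 8**
Reactants: 17 tetra-TBS hypholomine B
Product: 18 hypholomine B [(2S,3S)-2-(3,4-dihydroxyphenyl)-6-[(E)-2-(3,4-dihydroxyphenyl)ethenyl]-3-(4-hydroxy-2-oxo-2H-pyran-6-yl)-2,3-dihydro-4H-furo[3,2-c]pyran-4-one]
Conditions: HF·pyridine (excess), pyridine/THF, 0 °C → rt
Reagents that add atoms: none
Why: Buffered HF cleaves the four aryl silyl ethers (Si–F bond formation) without touching the pyranones, the styrene or the trans-dihydrofuran, so no stereocentre is affected.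

**Compound list**
1 | 3,4-dihydroxybenzaldehyde | O=Cc1ccc(O)c(O)c1 | starting material
2 | 3,4-bis(tert-butyldimethylsilyloxy)benzaldehyde | O=Cc1ccc(O[Si](C)(C)C(C)(C)C)c(O[Si](C)(C)C(C)(C)C)c1 | intermediate
3 | (triphenylphosphoranylidene)acetaldehyde | O=CC=P(c1ccccc1)(c1ccccc1)c1ccccc1 | starting material
4 | (E)-3-[3,4-bis(tert-butyldimethylsilyloxy)phenyl]prop-2-enal | O=C/C=C/c1ccc(O[Si](C)(C)C(C)(C)C)c(O[Si](C)(C)C(C)(C)C)c1 | intermediate
5 | 4-hydroxy-6-methyl-2H-pyran-2-one (triacetic acid lactone) | Cc1cc(O)cc(=O)o1 | starting material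
6 | dilithium salt of the O4,C7-dianion of 5 | [Li+].[Li+].[CH2-]c1cc([O-])cc(=O)o1 | intermediate
7 | 6-(2-Ar-2-hydroxyethyl)-4-hydroxy-2H-pyran-2-one (racemic aldol adduct) | O=c1cc(O)cc(CC(O)c2ccc(O[Si](C)(C)C(C)(C)C)c(O[Si](C)(C)C(C)(C)C)c2)o1 | intermediate
8 | 6-[(E)-2-Ar-ethenyl]-4-hydroxy-2H-pyran-2-one (di-TBS hispidin) | O=c1cc(O)cc(/C=C/c2ccc(O[Si](C)(C)C(C)(C)C)c(O[Si](C)(C)C(C)(C)C)c2)o1 | intermediate
9 | 3-bromo-6-[(E)-2-Ar-ethenyl]-4-hydroxy-2H-pyran-2-one | O=c1oc(/C=C/c2ccc(O[Si](C)(C)C(C)(C)C)c(O[Si](C)(C)C(C)(C)C)c2)cc(O)c1Br | intermediate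
10 | (1R,2S)-2-Ar-6-[(E)-2-Ar-ethenyl]-4,8-dioxo-5-oxaspiro[2.5]oct-6-ene-1-carbaldehyde (CHO trans to Ar; spiro carbon epimers) | O=C[C@@H]1[C@@H](c2ccc(O[Si](C)(C)C(C)(C)C)c(O[Si](C)(C)C(C)(C)C)c2)C12C(=O)OC(/C=C/c3ccc(O[Si](C)(C)C(C)(C)C)c(O[Si](C)(C)C(C)(C)C)c3)=CC2=O | intermediate
11 | 2,2,6-trimethyl-4H-1,3-dioxin-4-one | CC1=CC(=O)OC(C)(C)O1 | starting material
12 | lithium 2,2-dimethyl-6-methylidene-6H-1,3-dioxin-4-olate (dienolate of 11) | [Li+].[O-]C1=CC(=C)OC(C)(C)O1 | intermediate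
13 | 6-[2-hydroxy-2-(Sp)ethyl]-2,2-dimethyl-4H-1,3-dioxin-4-one (carbinol epimers; cyclopropane as in 10) | CC1(C)OC(CC(O)[C@@H]2[C@@H](c4ccc(O[Si](C)(C)C(C)(C)C)c(O[Si](C)(C)C(C)(C)C)c4)C23C(=O)OC(/C=C/c4ccc(O[Si](C)(C)C(C)(C)C)c(O[Si](C)(C)C(C)(C)C)c4)=CC3=O)=CC(=O)O1 | intermediate
14 | 6-[2-oxo-2-(Sp)ethyl]-2,2-dimethyl-4H-1,3-dioxin-4-one | CC1(C)OC(CC(=O)[C@@H]2[C@@H](c4ccc(O[Si](C)(C)C(C)(C)C)c(O[Si](C)(C)C(C)(C)C)c4)C23C(=O)OC(/C=C/c4ccc(O[Si](C)(C)C(C)(C)C)c(O[Si](C)(C)C(C)(C)C)c4)=CC3=O)=CC(=O)O1 | intermediate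
15 | 5-(Sp)pent-1-ene-1,3,5-trione (acylketene) | O=C=CC(=O)CC(=O)[C@@H]1[C@@H](c3ccc(O[Si](C)(C)C(C)(C)C)c(O[Si](C)(C)C(C)(C)C)c3)C12C(=O)OC(/C=C/c3ccc(O[Si](C)(C)C(C)(C)C)c(O[Si](C)(C)C(C)(C)C)c3)=CC2=O | intermediate
16 | 4-hydroxy-6-(Sp)-2H-pyran-2-one | O=c1cc(O)cc([C@@H]2[C@@H](c4ccc(O[Si](C)(C)C(C)(C)C)c(O[Si](C)(C)C(C)(C)C)c4)C23C(=O)OC(/C=C/c4ccc(O[Si](C)(C)C(C)(C)C)c(O[Si](C)(C)C(C)(C)C)c4)=CC3=O)o1 | intermediate
17 | (2S,3S)-2-Ar-6-[(E)-2-Ar-ethenyl]-3-(4-hydroxy-2-oxo-2H-pyran-6-yl)-2,3-dihydro-4H-furo[3,2-c]pyran-4-one (tetra-TBS hypholomine B) | O=c1cc(O)cc([C@H]2c3c(cc(/C=C/c4ccc(O[Si](C)(C)C(C)(C)C)c(O[Si](C)(C)C(C)(C)C)c4)oc3=O)O[C@@H]2c2ccc(O[Si](C)(C)C(C)(C)C)c(O[Si](C)(C)C(C)(C)C)c2)o1 | intermediate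
18 | hypholomine B | O=c1cc(O)cc([C@H]2c3c(cc(/C=C/c4ccc(O)c(O)c4)oc3=O)O[C@@H]2c2ccc(O)c(O)c2)o1 | target

**Step count and risks**
Total step count: 8. Longest linear sequence: 7 (steps 1, 3, 4, 5, 6, 7, 8).

The three steps most likely to fail are 5, 6 and 7; steps 5 and 7 carry the most risk.

Step 5 (the bromopyranone may be too weak a carbon nucleophile, may transfer Br+ to the enamine, or the formylcyclopropane may ring-open under amine catalysis). The fallback separates C–C bond formation from halogenation. It sets out from 8 and 4: the established iminium-catalysed Michael addition of a 4-hydroxypyranone to an enal (same (S)-prolinol catalyst, PhCO2H, CH2Cl2) gives the lactol (4S)-4-Ar-7-[(E)-2-Ar-ethenyl]-2-hydroxy-3,4-dihydro-2H,5H-pyrano[4,3-b]pyran-5-one F1. NBS then brominates the pyranone C3 of its open hydroxy-aldehyde form to give the 3-bromo-pyran-2,4-dione aldehyde F2. Enamine α-alkylation (pyrrolidine 20 mol%, Et3N, CH2Cl2) closes the cyclopropane trans to the aryl group and comes back to the route at 10.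

Step 6 (the basic dienolate may attack the enol lactone or the activated cyclopropane, or the alkoxide may translactonise). The fallback attaches the chain at the acid oxidation level with a neutral nucleophile. It sets out from 10: Pinnick oxidation (NaClO2, NaH2PO4, 2-methyl-2-butene) gives the spirocyclopropane carboxylic acid F3, and oxalyl chloride/cat. DMF gives the acid chloride F4. C-Acylation of the silyl dienol ether 2,2-dimethyl-6-methylidene-4-(trimethylsilyloxy)-6H-1,3-dioxine F5 (from 11, LDA, TMSCl) gives the β-keto-dioxinone directly and comes back to the route at 14, with no oxidation needed.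

Step 7 (possible closure through the lactone oxygen, E1 loss of the C3 proton from the benzylic cation with erosion of ee, or intermolecular trapping of the cation). The fallback uncouples and reorders the two ring formations. It sets out from 13: Sc(OTf)3 (5 mol%, CH2Cl2, −20 °C) effects the ring expansion first, under tight ion-pair conditions, to the trans-dihydrofuro[3,2-c]pyranone carbinol F6. Dess–Martin oxidation gives the dihydrofuranyl β-keto-dioxinone F7, and thermolysis (PhMe, 110 °C) then closes only the pendant pyranone and comes back to the route at 17.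

**Further compounds**
F1 | step 5 | (4S)-4-Ar-7-[(E)-2-Ar-ethenyl]-2-hydroxy-3,4-dihydro-2H,5H-pyrano[4,3-b]pyran-5-one (lactol epimers) | OC1C[C@@H](c3ccc(O[Si](C)(C)C(C)(C)C)c(O[Si](C)(C)C(C)(C)C)c3)c2c(O1)cc(/C=C/c3ccc(O[Si](C)(C)C(C)(C)C)c(O[Si](C)(C)C(C)(C)C)c3)oc2=O
F2 | step 5 | 3-bromo-3-[(1S)-1-Ar-3-oxopropyl]-6-[(E)-2-Ar-ethenyl]-2H-pyran-2,4(3H)-dione (C3 epimers) | O=CC[C@@H](c2ccc(O[Si](C)(C)C(C)(C)C)c(O[Si](C)(C)C(C)(C)C)c2)C1(Br)C(=O)OC(/C=C/c2ccc(O[Si](C)(C)C(C)(C)C)c(O[Si](C)(C)C(C)(C)C)c2)=CC1=O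
F3 | step 6 | (1R,2S)-2-Ar-6-[(E)-2-Ar-ethenyl]-4,8-dioxo-5-oxaspiro[2.5]oct-6-ene-1-carboxylic acid | OC(=O)[C@@H]1[C@@H](c2ccc(O[Si](C)(C)C(C)(C)C)c(O[Si](C)(C)C(C)(C)C)c2)C12C(=O)OC(/C=C/c3ccc(O[Si](C)(C)C(C)(C)C)c(O[Si](C)(C)C(C)(C)C)c3)=CC2=O
F4 | step 6 | (1R,2S)-2-Ar-6-[(E)-2-Ar-ethenyl]-4,8-dioxo-5-oxaspiro[2.5]oct-6-ene-1-carbonyl chloride | ClC(=O)[C@@H]1[C@@H](c2ccc(O[Si](C)(C)C(C)(C)C)c(O[Si](C)(C)C(C)(C)C)c2)C12C(=O)OC(/C=C/c3ccc(O[Si](C)(C)C(C)(C)C)c(O[Si](C)(C)C(C)(C)C)c3)=CC2=O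
F5 | step 6 | 2,2-dimethyl-6-methylidene-4-(trimethylsilyloxy)-6H-1,3-dioxine | C=C1C=C(O[Si](C)(C)C)OC(C)(C)O1
F6 | step 7 | 6-[2-hydroxy-2-(2-Ar-6-[(E)-2-Ar-ethenyl]-4-oxo-2,3-dihydro-4H-furo[3,2-c]pyran-3-yl)ethyl]-2,2-dimethyl-4H-1,3-dioxin-4-one (2,3-trans; ring configuration as in 17; carbinol epimers) | CC1(C)OC(CC(O)[C@H]2c3c(cc(/C=C/c4ccc(O[Si](C)(C)C(C)(C)C)c(O[Si](C)(C)C(C)(C)C)c4)oc3=O)O[C@@H]2c2ccc(O[Si](C)(C)C(C)(C)C)c(O[Si](C)(C)C(C)(C)C)c2)=CC(=O)O1
F7 | step 7 | 6-[2-oxo-2-(2-Ar-6-[(E)-2-Ar-ethenyl]-4-oxo-2,3-dihydro-4H-furo[3,2-c]pyran-3-yl)ethyl]-2,2-dimethyl-4H-1,3-dioxin-4-one (2,3-trans; ring configuration as in 17) | CC1(C)OC(CC(=O)[C@H]2c3c(cc(/C=C/c4ccc(O[Si](C)(C)C(C)(C)C)c(O[Si](C)(C)C(C)(C)C)c4)oc3=O)O[C@@H]2c2ccc(O[Si](C)(C)C(C)(C)C)c(O[Si](C)(C)C(C)(C)C)c2)=CC(=O)O1
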